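The plan traces carbocycle A (C1 ketone, C2 bearing the hexanoic acid chain, C3 enol, C4 and C5 shared with the dihydropyranone, C6 quaternary) back to a cyclobutenone. The key step exploits the alternating oxygens at C1, C3 and C5 of this fully substituted ring. Its precursor is a spiro 3-siloxycyclobutenone (ring atoms C5, C6, C1, C2), joined by a ketene–siloxyalkyne [2+2] from a pinene-derived alkyne and an organocatalytically made enol lactone. It opens (4π) and recloses (6π) onto its exocyclic enol-ester C3=C4 bond. One operation gives the six-membered ring, pentasubstituted, with three chemically distinct oxygens. Chromanone annulation and catalyst-controlled dearomative prenylation at C6 follow.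

Key step: step 8

Remark: C1–C6 are the locants of carbocycle A defined above and O1/O3/O5 the oxygens on them; Cb = [(1S,3R)-2,2-dimethyl-3-(prop-1-en-2-yl)cyclobutyl]methyl; methyl prenyl carbonate, both antipodes of the chiral catalysts and (S)-but-3-en-2-ol are taken as catalogue items.

Step 1
Reactants: 1 (+)-α-pinene
Product: 2 cis-pinonic acid (1S,3S)
Conditions: RuCl3·xH2O (2 mol %), NaIO4 (4 equiv), EtOAc–MeCN–H2O, 0 °C to rt
Reagents that add atoms: sodium periodate, [Na+].[O-]I(=O)(=O)=O
Why: Catalytic RuO4/periodate oxidative cleavage of the trisubstituted alkene gives the methyl ketone and the acid, and both cyclobutane stereocentres are bought with 1 and stay cis because they were the bridgeheads of the bicycle.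

Step 2
Reactants: 2 cis-pinonic acid
Product: 3 methyl cis-pinonate
Conditions: MeOH, TsOH·H2O (5 mol %), 40 °C
Reagents that add atoms: methanol, CO
Why: Fischer esterification under mild acid catalysis should leave the epimerisable ring carbon next to the acetyl group untouched.

Step 3
Reactants: 3 methyl cis-pinonate
Product: 4 methyl 2-[(1S,3R)-2,2-dimethyl-3-(prop-1-en-2-yl)cyclobutyl]acetate
Conditions: Ph3PCH3Br (1.3 equiv), KOt-Bu (1.2 equiv), THF, 0 °C to rt
Reagents that add atoms: methyltriphenylphosphonium bromide, C[P+](c1ccccc1)(c1ccccc1)c1ccccc1.[Br-]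
Why: Wittig methylenation takes the ketone in preference to the ester, and the excess of phosphonium salt over base should prevent epimerisation of the adjacent ring stereocentre.

Step 4
Reactants: 4 methyl 2-[(1S,3R)-2,2-dimethyl-3-(prop-1-en-2-yl)cyclobutyl]acetate
Product: 6 siloxyalkyne Cb–C≡C–OTIPS, via lithium ynolate 5 (not isolated)
Conditions: CH2Br2, LiTMP, THF, −78 °C, then 4; n-BuLi, −78 °C to rt; TIPSOTf, −78 to 0 °C
Reagents that add atoms: dibromomethane, BrCBr; triisopropylsilyl trifluoromethanesulfonate, CC(C)[Si](OS(=O)(=O)C(F)(F)F)(C(C)C)C(C)C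
Why: This is a Kowalski ester homologation stopped at the ynolate, in which LiCHBr2 addition, bromine–lithium exchange and a 1,2-shift give 5, which the bulky silyl triflate traps on oxygen, and no stereocentre takes part.

Step 5
Reactants: 7 (E)-hex-2-enal; 8 tert-butyl acetoacetate
Product: 9 tert-butyl (4S)-6-methyl-2-oxo-4-propyl-3,4-dihydro-2H-pyran-5-carboxylate
Conditions: aminoindanol-derived N-mesityl triazolium chloride (10 mol %, antipode giving 4S), DBU (15 mol %), 3,3',5,5'-tetra-tert-butyldiphenoquinone (1.1 equiv), PhMe, rt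
Reagents that add atoms: none
Why: Oxidative N-heterocyclic-carbene catalysis (α,β-unsaturated acyl azolium, Michael addition, then enol lactonisation) joins 7 and 8, and the chiral azolium shields one face of the β-carbon, which sets the propyl-bearing stereocentre as S.

Step 6
Reactants: 9 tert-butyl (4S)-6-methyl-2-oxo-4-propyl-3,4-dihydro-2H-pyran-5-carboxylate
Product: 10 (4S)-6-methyl-2-oxo-4-propyl-3,4-dihydro-2H-pyran-5-carboxylic acid
Conditions: TFA–CH2Cl2 (1:4), rt
Reagents that add atoms: none
Why: Acidolysis of the tert-butyl ester (E1 loss of isobutene) should leave the enol lactone and the stereocentre untouched.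

Step 7
Reactants: 10 (4S)-6-methyl-2-oxo-4-propyl-3,4-dihydro-2H-pyran-5-carboxylic acid; 6 siloxyalkyne Cb–C≡C–OTIPS
Product: 13 spiro cyclobutenone (9S)-2-Cb-5-methylidene-9-propyl-3-(triisopropylsilyloxy)-6-oxaspiro[3.5]non-2-ene-1,7-dione (both C4 epimers), via acid chloride 11 (not isolated), via vinylketene 12 (not isolated)
Conditions: (COCl)2, DMF (cat.), CH2Cl2, 0 °C to rt, evaporate; slow addition to 6 and Et3N (1.5 equiv), PhMe, rt
Reagents that add atoms: none
Why: 1,4-Dehydrochlorination of 11 through its vinylogous methyl group gives vinylketene 12, and in the regioselective ketene–ynol ether [2+2] cycloaddition the Cb-bearing alkyne carbon bonds to the ketene carbonyl carbon, while the new spiro centre may form as a mixture because step 8 erases it.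

Step 8
Reactants: 13 spiro cyclobutenone
Product: 16 phenol (4S)-7-hydroxy-6-Cb-4-propyl-5-(triisopropylsilyloxy)chroman-2-one, via dienylketene 14 (not isolated), via cyclohexadienone 15 (not isolated)
Conditions: PhMe (0.05 M), BHT (cat.), 110 °C, sealed tube
Reagents that add atoms: none
Why: Heating opens the cyclobutenone by conrotatory 4π cleavage of the C5–C2 bond to dienylketene 14, whose ketene carbon C5 bonds to the methylene carbon C4 in a disrotatory 6π electrocyclisation to cyclohexa-2,4-dienone 15, and a proton shift from C4 to O5 then gives phenol 16. The closest known reaction type is the second half of the Danheiser benzannulation, the thermal ring expansion of a 4-alkenylcyclobutenone that is also the basis of the Moore rearrangement. The only ring closed is carbocycle A, by 6π electrocyclisation, so the four-membered ring C5–C6–C1–C2 grows by the two atoms C3 and C4, while the lactone ring merely changes from spiro to fused. No stereocentre is created: the spiro carbon C2 becomes sp2, and the propyl-bearing centre and the two cyclobutane centres are spectators. The step needs inward rotation of the alkenyl arm at C2, which is secured because the 4π opening is reversible, only the isomer of 14 with C3 cis to the ketene can cyclise, and aromatisation drains the equilibrium. The substitution pattern needs no further control because it is written into the connectivity of 13 (Cb on C6, silyl ether on C1, lactone oxygen on C3, free phenol at C5, hydrogen only at C4).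

Step 9
Reactants: 16 phenol
Product: 17 salicylaldehyde (4S)-7-hydroxy-2-oxo-6-Cb-4-propyl-5-(triisopropylsilyloxy)chromane-8-carbaldehyde
Conditions: MgCl2 (2 equiv), Et3N (4 equiv), (CH2O)n (7 equiv), THF, 65 °C; 1 M HCl work-up
Reagents that add atoms: paraformaldehyde (as formaldehyde), C=O
Why: In the Casnati–Skattebøl ortho-formylation the magnesium phenoxide delivers formaldehyde to C4, the only free ring position, and a second formaldehyde oxidises the benzylic alkoxide, all without the strong acid that would ionise the isopropenylcyclobutane.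

Step 10
Reactants: 17 salicylaldehyde
Product: 18 tigloyl phenol (4S)-7-hydroxy-8-[(E)-2-methylbut-2-enoyl]-6-Cb-4-propyl-5-(triisopropylsilyloxy)chroman-2-one
Conditions: [RhCl(cod)]2 (2.5 mol %), dppf (5 mol %), Na2CO3 (5 mol %), but-2-yne (5 equiv), PhMe, 80 °C, sealed tube
Reagents that add atoms: but-2-yne, CC#CC
Why: Phenoxide-chelation-assisted Rh(I) alkyne hydroacylation adds acyl and hydrogen syn across but-2-yne, which gives the E (tigloyl) enone under non-acidic conditions, and the hindered 1,1-disubstituted alkene should not compete with the alkyne.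

Step 11
Reactants: 18 tigloyl phenol
Product: 19 tricycle with cis-(2R,3S)-2,3-dimethylchroman-4-one on O5/C4 and (4S)-4-propyl lactone on O3/C2 and C1–OTIPS and C6–Cb
Conditions: (−)-quinine (20 mol %), PhCl, 10–15 °C
Reagents that add atoms: none
Why: In this cinchona-alkaloid-catalysed intramolecular oxa-Michael addition (6-endo-trig closure through O5, the only free flanking oxygen since O3 is locked in the lactone) the quinuclidine nitrogen activates the phenol and the C9 hydroxyl the enone, which fixes the attacked face of the β-carbon (chromanone C2, R), and kinetic protonation of the enolate by the ammonium ion gives the cis partner (chromanone C3, S).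

Step 12
Reactants: 19 tricycle
Product: 21 methyl (3S)-3-[(2R,3S)-5,7-dihydroxy-2,3-dimethyl-4-oxo-8-Cb-chroman-6-yl]hexanoate, via phenol lactone 20 (not isolated)
Conditions: TBAF (1.1 equiv), THF–MeOH (1:1), 0 °C to rt; AcOH quench
Reagents that add atoms: methanol, CO
Why: Fluoride desilylation gives the phenoxide of 20, which is basic enough to catalyse methanolysis (transesterification) of the aryl lactone but, being conjugated with the chromanone carbonyl, lowers the acidity of the neighbouring C–H so that the cis-dimethyl unit should not epimerise.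

Step 13
Reactants: 21 methyl ester diphenol
Product: 22 methyl (3S)-3-[(2R,3S,8R)-5-hydroxy-2,3-dimethyl-8-(3-methylbut-2-en-1-yl)-4,7-dioxo-8-Cb-3,4,7,8-tetrahydro-2H-chromen-6-yl]hexanoate
Conditions: Pd2(dba)3·CHCl3 (2.5 mol %), (R,R)-DACH-phenyl bis(2-diphenylphosphinobenzamide) ligand (7.5 mol %), methyl prenyl carbonate (1.3 equiv), PhMe, 0 °C to rt
Reagents that add atoms: methyl prenyl carbonate, COC(=O)OCC=C(C)C
Why: In this palladium-catalysed asymmetric allylic dearomatisation (Tsuji–Trost type, neutral carbonate variant) O-prenylation is reversible, C4 is blocked by the chelated acyl group and C2 by its secondary alkyl group, so C6 takes up the prenyl unit at its CH2 terminus on the face of the flat phenoxide left open by the ligand pocket (this sets C6 as R, with the ligand antipode in reserve should a pilot run show the opposite sense), and the hydrogen-bonded vinylogous acid that results should make the C–C bond formation irreversible.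

Step 14
Reactants: 22 methyl ester
Product: 23 target acid CNP0364345.1
Conditions: LiOH (4 equiv), THF–H2O (3:1), 0 °C to rt; 1 M HCl to pH 3
Reagents that add atoms: lithium hydroxide, [Li+].[OH-]
Why: In this saponification ring A is deprotonated first to the delocalised enolate of the vinylogous acid, which should shield the chromanone α-carbon from enolisation and the pyranone from retro-oxa-Michael opening, so all six stereocentres should persist.

Compound list
1 | (+)-α-pinene, (1R,5R)-2,6,6-trimethylbicyclo[3.1.1]hept-2-ene | CC1=CC[C@@H]2C[C@H]1C2(C)C | starting material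
2 | cis-pinonic acid, 2-[(1S,3S)-3-acetyl-2,2-dimethylcyclobutyl]acetic acid | CC(=O)[C@H]1C[C@@H](CC(=O)O)C1(C)C | intermediate
3 | methyl 2-[(1S,3S)-3-acetyl-2,2-dimethylcyclobutyl]acetate | CC(=O)[C@H]1C[C@@H](CC(=O)OC)C1(C)C | intermediate
4 | methyl 2-[(1S,3R)-2,2-dimethyl-3-(prop-1-en-2-yl)cyclobutyl]acetate | C=C(C)[C@H]1C[C@@H](CC(=O)OC)C1(C)C | intermediate
5 | lithium 3-[(1S,3R)-2,2-dimethyl-3-(prop-1-en-2-yl)cyclobutyl]prop-1-yn-1-olate | C=C(C)[C@H]1C[C@@H](CC#C[O-])C1(C)C.[Li+] | intermediate
6 | ({3-[(1S,3R)-2,2-dimethyl-3-(prop-1-en-2-yl)cyclobutyl]prop-1-yn-1-yl}oxy)triisopropylsilane | C=C(C)[C@H]1C[C@@H](CC#CO[Si](C(C)C)(C(C)C)C(C)C)C1(C)C | intermediate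
7 | (E)-hex-2-enal | CCC/C=C/C=O | starting material
8 | tert-butyl acetoacetate | CC(=O)CC(=O)OC(C)(C)C | starting material
9 | tert-butyl (4S)-6-methyl-2-oxo-4-propyl-3,4-dihydro-2H-pyran-5-carboxylate | CCC[C@H]1CC(=O)OC(C)=C1C(=O)OC(C)(C)C | intermediate
10 | (4S)-6-methyl-2-oxo-4-propyl-3,4-dihydro-2H-pyran-5-carboxylic acid | CCC[C@H]1CC(=O)OC(C)=C1C(=O)O | intermediate
11 | (4S)-6-methyl-2-oxo-4-propyl-3,4-dihydro-2H-pyran-5-carbonyl chloride | CCC[C@H]1CC(=O)OC(C)=C1C(=O)Cl | intermediate
12 | vinylketene, (4S)-6-methylidene-5-(oxomethylidene)-4-propyloxan-2-one | CCC[C@H]1CC(=O)OC(=C)C1=C=O | intermediate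
13 | (9S)-2-{[(1S,3R)-2,2-dimethyl-3-(prop-1-en-2-yl)cyclobutyl]methyl}-5-methylidene-9-propyl-3-(triisopropylsilyloxy)-6-oxaspiro[3.5]non-2-ene-1,7-dione (spiro carbon C4 as epimer mixture, left undefined) | C=C(C)[C@H]1C[C@@H](CC2=C(O[Si](C(C)C)(C(C)C)C(C)C)C3(C2=O)C(=C)OC(=O)C[C@@H]3CCC)C1(C)C | intermediate
14 | dienylketene from 4π opening of 13 (C3 cis to the ketene arm) | C=C(C)[C@H]1C[C@@H](CC(=C=O)/C(O[Si](C(C)C)(C(C)C)C(C)C)=C2\C(=C)OC(=O)C[C@@H]2CCC)C1(C)C | intermediate
15 | cyclohexa-2,4-dienone, keto tautomer of 16 (C5=O, C4H2) | C=C(C)[C@H]1C[C@@H](CC2=C(O[Si](C(C)C)(C(C)C)C(C)C)C3=C(CC2=O)OC(=O)C[C@@H]3CCC)C1(C)C | intermediate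
16 | (4S)-6-{[(1S,3R)-2,2-dimethyl-3-(prop-1-en-2-yl)cyclobutyl]methyl}-7-hydroxy-4-propyl-5-(triisopropylsilyloxy)chroman-2-one | C=C(C)[C@H]1C[C@@H](Cc2c(O)cc3OC(=O)C[C@H](CCC)c3c2O[Si](C(C)C)(C(C)C)C(C)C)C1(C)C | intermediate
17 | 8-carbaldehyde of 16 | C=C(C)[C@H]1C[C@@H](Cc2c(O)c(C=O)c3OC(=O)C[C@H](CCC)c3c2O[Si](C(C)C)(C(C)C)C(C)C)C1(C)C | intermediate
18 | 8-[(E)-2-methylbut-2-enoyl] derivative of 16 | C=C(C)[C@H]1C[C@@H](Cc2c(O)c(C(=O)/C(C)=C/C)c3OC(=O)C[C@H](CCC)c3c2O[Si](C(C)C)(C(C)C)C(C)C)C1(C)C | intermediate
19 | tricycle: cis-(2R,3S)-2,3-dimethylchroman-4-one (O5/C4) fused to the (4S)-4-propyldihydrocoumarin (O3/C2), C1–OTIPS, C6–Cb | C=C(C)[C@H]1C[C@@H](Cc2c3O[C@H](C)[C@H](C)C(=O)c3c4OC(=O)C[C@H](CCC)c4c2O[Si](C(C)C)(C(C)C)C(C)C)C1(C)C | intermediate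
20 | desilylated tricycle (C1–OH, lactone intact) | C=C(C)[C@H]1C[C@@H](Cc2c3O[C@H](C)[C@H](C)C(=O)c3c4OC(=O)C[C@H](CCC)c4c2O)C1(C)C | intermediate
21 | methyl (3S)-3-[(2R,3S)-8-{[(1S,3R)-2,2-dimethyl-3-(prop-1-en-2-yl)cyclobutyl]methyl}-5,7-dihydroxy-2,3-dimethyl-4-oxochroman-6-yl]hexanoate | C=C(C)[C@H]1C[C@@H](Cc2c3O[C@H](C)[C@H](C)C(=O)c3c(O)c([C@@H](CCC)CC(=O)OC)c2O)C1(C)C | intermediate
22 | methyl ester of the target, (3S,2R,3S,8R) as in 23 | C=C(C)[C@H]1C[C@@H](C[C@@]2(CC=C(C)C)C(=O)C([C@@H](CCC)CC(=O)OC)=C(O)C3=C2O[C@H](C)[C@H](C)C3=O)C1(C)C | intermediate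
23 | (3S)-3-[(2R,3S,8R)-8-{[(1S,3R)-2,2-dimethyl-3-(prop-1-en-2-yl)cyclobutyl]methyl}-5-hydroxy-2,3-dimethyl-8-(3-methylbut-2-en-1-yl)-4,7-dioxo-3,4,7,8-tetrahydro-2H-chromen-6-yl]hexanoic acid | C=C(C)[C@H]1C[C@@H](C[C@@]2(CC=C(C)C)C(=O)C([C@@H](CCC)CC(=O)O)=C(O)C3=C2O[C@H](C)[C@H](C)C3=O)C1(C)C | target

Total step count: 14. Longest linear sequence: 12 (steps 1–4 and 7–14, from 1).

Steps most likely to fail

(a) Step 13. The ligand may discriminate poorly between the two faces of the flat phenoxide, or the prenyl transfer may end at O1 or C2. The fallback replaces catalyst control by a [3,3] chirality transfer and sets out from 21.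
- The non-chelated C1–OH is etherified under Mitsunobu conditions (PPh3, DIAD, THF, sonication) with (S)-but-3-en-2-ol. Inversion gives the (R)-but-3-en-2-yl aryl ether F1.
- Heating in toluene (Eu(fod)3 if needed) should bring about a dearomative ortho-Claisen rearrangement through a chair transition state with the methyl group equatorial. This carries the allyl unit to the face of C6 required for 8R and gives the (E)-crotyl dienone F2. C2 is the more hindered ortho position, and the para position C4 carries the acyl group.
- Cross-metathesis with 2-methylbut-2-ene (second-generation ruthenium catalyst, CH2Cl2, 40 °C) trims crotyl to prenyl and comes back to the route at 22.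

(b) Step 7. The vinylketene may oligomerise, or the ammonium salt may decompose the siloxyalkyne before the cycloaddition. The fallback separates ketene generation from the amine and sets out from 10.
- Acid chloride 11 is dehydrochlorinated with Et3N at high dilution without a trap, so that 12 closes (4π) to the fused cyclobutenone F3, which is purified.
- Heating F3 with 6 in toluene under amine-free Danheiser benzannulation conditions reopens it to 12, forms 13 in the flask and lets it expand through 14 and 15. The fallback comes back to the route at 16.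

(c) Step 11. The reversible oxa-Michael addition may give a poor cis/trans or facial preference, or resident and catalyst chirality may be mismatched. The fallback sets both centres by reduction instead of addition and sets out from 18.
- Cyclisation with Et3N and dehydrogenation with DDQ in the same flask gives the 2,3-dimethylchromone F4.
- Copper hydride asymmetric conjugate reduction (Cu(OAc)2, DTBM-SEGPHOS antipode chosen for 2R, PMHS, t-BuOH, PhMe) sets chromanone C2. Kinetic protonation of the enolate opposite to the 2-methyl group should give the cis C3 centre. The fallback comes back to the route at 19.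

Further compounds
F1 | step 13 | methyl (3S)-3-[(2R,3S)-7-[(2R)-but-3-en-2-yloxy]-8-Cb-5-hydroxy-2,3-dimethyl-4-oxochroman-6-yl]hexanoate | C=C(C)[C@H]1C[C@@H](Cc2c3O[C@H](C)[C@H](C)C(=O)c3c(O)c([C@@H](CCC)CC(=O)OC)c2O[C@H](C)C=C)C1(C)C
F2 | step 13 | methyl (3S)-3-[(2R,3S,8R)-8-[(E)-but-2-en-1-yl]-8-Cb-5-hydroxy-2,3-dimethyl-4,7-dioxo-3,4,7,8-tetrahydro-2H-chromen-6-yl]hexanoate | C=C(C)[C@H]1C[C@@H](C[C@@]2(C/C=C/C)C(=O)C([C@@H](CCC)CC(=O)OC)=C(O)C3=C2O[C@H](C)[C@H](C)C3=O)C1(C)C
F3 | step 7 | (5S)-5-propyl-2-oxabicyclo[4.2.0]oct-1(6)-ene-3,7-dione | O=C1CC2=C1[C@@H](CCC)CC(=O)O2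
F4 | step 11 | 2,3-dimethylchromone analogue of 19 (C2=C3 double bond in the pyranone) | C=C(C)[C@H]1C[C@@H](Cc2c3OC(C)=C(C)C(=O)c3c4OC(=O)C[C@H](CCC)c4c2O[Si](C(C)C)(C(C)C)C(C)C)C1(C)C
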